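**Retrosynthetic overview**
- The target is the octa-O-benzyl ether after hydrogenolysis. The strategy rests on the tetrahydrofuran ring O1'–C2'–C3'–C4'–C5': C2' is a benzylic ether carbon (4-hydroxyphenyl and O1' on it) in a 1,5 relationship to C3', so the C2'–C3' bond is cut as the retron of an intramolecular carbene C–H insertion.
- The C3' carbene comes from a diazo compound with C4'/C5' anti and a 4-benzyloxybenzyl group on O1'. The diazo compound is made from the C3' ketone through an N-silyl hydrazone, so that the acidic C4'–H never meets free hydrazine.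
- The ketone is cut at C3'–C4(aryl): a 4-lithio-2,3-dihydrobenzofuran adds to an α-aryl-β-alkoxy aldehyde, whose C4' and C5' centres come from an auxiliary-controlled magnesium-catalysed anti-aldol reaction.
- The trans-2,3-diaryl-2,3-dihydrobenzofuran with a bromine at C4 is made by an enantioselective donor/donor carbene insertion into a benzyl ether C–H bond, followed by acid epimerisation at C2.
- Ring order: furan ring of the dihydrobenzofuran first (step 13), tetrahydrofuran last (step 19).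

Key step: step 19

Assumption: Rh2(S-PTAD)4 is taken as the catalyst enantiomer that sets (3S) at the dihydrobenzofuran in step 13; should the sense of induction be the opposite, Rh2(R-PTAD)4 is used there and nothing else changes.

Shorthand in names: DBF = the (2S,3S)-6-(benzyloxy)-2-[4-(benzyloxy)phenyl]-3-[3,5-bis(benzyloxy)phenyl]-2,3-dihydro-1-benzofuran-4-yl group. Primed locants (O1', C2'–C5') refer to the tetrahydrofuran and its open-chain precursors.

**Route**

Step 1
Reactants: 1 2-[3,5-bis(benzyloxy)phenyl]acetic acid; 2 (R)-4-benzyl-1,3-oxazolidin-2-one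
Product: 4 (R)-4-benzyl-3-{[3,5-bis(benzyloxy)phenyl]acetyl}-1,3-oxazolidin-2-one, via mixed pivalic anhydride 3 (not isolated)
Conditions: PivCl, Et3N, THF, −20 °C; then 2, LiCl, −20 °C → rt
Reagents that add atoms: none
Why: N-acylation of the oxazolidinone by the mixed anhydride (LiCl-assisted imide formation) installs the auxiliary that will control C4' and C5'; no stereocentre is formed.

Step 2
Reactants: 4 arylacetyl oxazolidinone; 5 4-(benzyloxy)benzaldehyde
Product: 7 (R)-4-benzyl-3-{(2S,3R)-3-[4-(benzyloxy)phenyl]-2-[3,5-bis(benzyloxy)phenyl]-3-hydroxypropanoyl}-1,3-oxazolidin-2-one, via trimethylsilyl ether 6 (not isolated)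
Conditions: MgCl2 (20 mol%), Et3N, TMSCl, EtOAc, rt; then PPTS (cat.), MeOH, 0 °C
Reagents that add atoms: none
Why: Magnesium chloride-catalysed direct anti-aldol reaction of an N-acyloxazolidinone (Evans anti-aldol): the magnesium-chelated Z-enolate is attacked by the aldehyde on the face away from the auxiliary benzyl group through a boat-like transition state, which sets C4' as (2S) and, the addition being anti, C5' as (3R), while silylation of the aldolate turns the catalyst over and blocks retro-aldol.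

Step 3
Reactants: 8 [4-(benzyloxy)phenyl]methanol
Product: 9 4-(benzyloxy)benzyl 2,2,2-trichloroacetimidate
Conditions: Cl3CCN, DBU (cat.), CH2Cl2, 0 °C; used crude
Reagents that add atoms: trichloroacetonitrile, N#CC(Cl)(Cl)Cl
Why: Base-catalysed addition of the benzylic alcohol to trichloroacetonitrile gives the imidate, an alkylating agent that is activated by acid and needs no base.

Step 4
Reactants: 7 anti aldol adduct; 9 trichloroacetimidate
Product: 10 (R)-4-benzyl-3-{(2S,3R)-3-[4-(benzyloxy)phenyl]-3-{[4-(benzyloxy)benzyl]oxy}-2-[3,5-bis(benzyloxy)phenyl]propanoyl}-1,3-oxazolidin-2-one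
Conditions: La(OTf)3 (5 mol%), toluene, 0 °C → rt
Reagents that add atoms: none
Why: Lewis acid-catalysed O-alkylation by the trichloroacetimidate puts the 4-benzyloxybenzyl group on the C5' oxygen without base, so the aldol adduct cannot undergo retro-aldol cleavage and C4' and C5' are not touched.

Step 5
Reactants: 10 ether imide
Product: 11 (2R,3R)-3-[4-(benzyloxy)phenyl]-3-{[4-(benzyloxy)benzyl]oxy}-2-[3,5-bis(benzyloxy)phenyl]propan-1-ol
Conditions: LiBH4, MeOH (1 equiv), THF, 0 °C
Reagents that add atoms: none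
Why: Hydride reduction of the exocyclic imide carbonyl (reductive auxiliary cleavage) releases the primary alcohol and the recoverable oxazolidinone without a base able to epimerise C4'.

Step 6
Reactants: 11 primary alcohol
Product: 12 (2S,3R)-3-[4-(benzyloxy)phenyl]-3-{[4-(benzyloxy)benzyl]oxy}-2-[3,5-bis(benzyloxy)phenyl]propanal
Conditions: Dess–Martin periodinane, NaHCO3, CH2Cl2, 0 °C; used crude
Reagents that add atoms: none
Why: Dess–Martin oxidation gives the aldehyde under buffered, non-enolising conditions, and the configurationally sensitive α-aryl aldehyde is carried on without chromatography.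

Step 7
Reactants: 13 1,3-bis(benzyloxy)-5-bromobenzene
Product: 14 2,4-bis(benzyloxy)-6-bromobenzaldehyde
Conditions: POCl3, DMF, 0 → 90 °C; then ice-water
Reagents that add atoms: N,N-dimethylformamide, CN(C)C=O; water, O
Why: Vilsmeier–Haack formylation takes place at the position ortho to one benzyloxy group and para to the other (next to bromine), the less hindered of the two doubly activated sites.

Step 8
Reactants: 14 bromo aldehyde
Product: 15 4-(benzyloxy)-2-bromo-6-hydroxybenzaldehyde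
Conditions: MgBr2·OEt2, toluene/Et2O, 70 °C; 1 M HCl work-up
Reagents that add atoms: none
Why: Chelation of magnesium between the aldehyde oxygen and the ortho ether oxygen directs bromide to that benzyl group only (chelation-directed debenzylation), leaving the para benzyl ether in place.

Step 9
Reactants: 15 salicylaldehyde; 16 4-(benzyloxy)benzyl chloride
Product: 17 4-(benzyloxy)-2-{[4-(benzyloxy)benzyl]oxy}-6-bromobenzaldehyde
Conditions: K2CO3, Bu4NI (cat.), DMF, 50 °C
Reagents that add atoms: none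
Why: Williamson alkylation of the phenoxide installs the benzyl ether whose CH2 group will later become C2 of the dihydrobenzofuran.

Step 10
Reactants: 13 1,3-bis(benzyloxy)-5-bromobenzene; 17 aldehyde
Product: 19 (4-(benzyloxy)-2-{[4-(benzyloxy)benzyl]oxy}-6-bromophenyl)[3,5-bis(benzyloxy)phenyl]methanol (racemic), via arylmagnesium bromide 18 (not isolated)
Conditions: Mg, I2 (cat.), THF, 45 °C; then 17, −20 → 0 °C; aq. NH4Cl
Reagents that add atoms: none
Why: Grignard addition to the aldehyde is much faster than any exchange at the aryl bromide of 17, and the new carbinol centre is removed in the next step.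

Step 11
Reactants: 19 diaryl carbinol
Product: 20 (4-(benzyloxy)-2-{[4-(benzyloxy)benzyl]oxy}-6-bromophenyl)[3,5-bis(benzyloxy)phenyl]methanone
Conditions: Dess–Martin periodinane, NaHCO3, CH2Cl2, rt
Reagents that add atoms: none
Why: Dess–Martin oxidation of the doubly benzylic alcohol gives the benzophenone without touching the benzyl ethers.

Step 12
Reactants: 20 benzophenone
Product: 21 hydrazone of 20 (E/Z mixture)
Conditions: N2H4·H2O (20 equiv), AcOH (cat.), EtOH, 90 °C, sealed tube
Reagents that add atoms: hydrazine, NN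
Why: Acid-catalysed condensation with excess hydrazine is forced at the hindered diaryl ketone, which has no stereocentre or enolisable position to lose.

Step 13
Reactants: 21 hydrazone
Product: 23 (2R,3S)-6-(benzyloxy)-2-[4-(benzyloxy)phenyl]-3-[3,5-bis(benzyloxy)phenyl]-4-bromo-2,3-dihydro-1-benzofuran (cis), via diaryldiazomethane 22 (not isolated)
Conditions: MnO2, CH2Cl2, 0 °C; filtered through Celite into Rh2(S-PTAD)4 (1 mol%), CH2Cl2, 0 °C
Reagents that add atoms: none
Why: Hydrazone oxidation gives the diaryldiazomethane, whose rhodium carbene inserts into the ortho benzyl ether C–H bond (donor/donor carbene 1,5 C–H insertion) to close the furan ring as the cis-2,3-diaryl isomer, the chiral carboxylate fixing the absolute sense at C3, the centre that is kept to the end.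

Step 14
Reactants: 23 cis-dihydrobenzofuran
Product: 24 (2S,3S)-6-(benzyloxy)-2-[4-(benzyloxy)phenyl]-3-[3,5-bis(benzyloxy)phenyl]-4-bromo-2,3-dihydro-1-benzofuran (trans)
Conditions: TFA (5 equiv), CH2Cl2, 0 °C → rt
Reagents that add atoms: none
Why: Acid-mediated epimerisation: reversible ionisation of the C2–O bond to the 4-benzyloxybenzylic cation and reclosure deliver the thermodynamically preferred trans isomer by inversion at C2 only, C3 being untouched.

Step 15
Reactants: 24 trans-4-bromodihydrobenzofuran; 12 aldehyde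
Product: 26 (1RS,2R,3R)-3-[4-(benzyloxy)phenyl]-3-{[4-(benzyloxy)benzyl]oxy}-2-[3,5-bis(benzyloxy)phenyl]-1-(DBF)propan-1-ol, via aryllithium 25 (not isolated)
Conditions: t-BuLi (2.0 equiv), THF, −78 °C; then 12, −78 °C; AcOH, −78 °C
Reagents that add atoms: none
Why: Bromine–lithium exchange followed by addition of the aryllithium to the aldehyde forms the C3'–C4(aryl) bond at a temperature where carbonyl addition outruns enolisation, and the C3' carbinol configuration is irrelevant because it is oxidised next.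

Step 16
Reactants: 26 carbinol
Product: 27 (2S,3R)-3-[4-(benzyloxy)phenyl]-3-{[4-(benzyloxy)benzyl]oxy}-2-[3,5-bis(benzyloxy)phenyl]-1-(DBF)propan-1-one
Conditions: Dess–Martin periodinane, NaHCO3, CH2Cl2, 0 °C → rt
Reagents that add atoms: none
Why: Dess–Martin oxidation gives the aryl ketone under buffered conditions that do not enolise the acidic C4' position.

Step 17
Reactants: 27 ketone
Product: 28 N-(tert-butyldimethylsilyl)hydrazone of 27 (C4'/C5' anti; 2R,3R by the priority rules)
Conditions: TBSNHNHTBS (1.5 equiv), Sc(OTf)3 (1 mol%), ClCH2CH2Cl, 60 °C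
Reagents that add atoms: 1,2-bis(tert-butyldimethylsilyl)hydrazine, CC(C)(C)[Si](C)(C)NN[Si](C)(C)C(C)(C)C
Why: Scandium triflate-catalysed condensation of the silylhydrazine with the ketone needs no free hydrazine, so the acidic C4'–H and the β-alkoxy group are not exposed to base-induced epimerisation or E1cB loss, and silanol is the only by-product.

Step 18
Reactants: 28 N-silyl hydrazone
Product: 30 (2R,3R)-3-[4-(benzyloxy)phenyl]-3-{[4-(benzyloxy)benzyl]oxy}-2-[3,5-bis(benzyloxy)phenyl]-1-diazo-1-(DBF)propane, via free hydrazone 29 (not isolated)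
Conditions: TBAF/AcOH (1:1, 1.2 equiv), THF, 0 °C; aq. NaHCO3 wash; then MnO2, CH2Cl2, 0 °C; cold filtration through Celite, solution used at once
Reagents that add atoms: none
Why: Fluoride removes the N-silyl group and MnO2 dehydrogenates the N-unsubstituted hydrazone to the diazo compound (hydrazone oxidation) at a temperature where the aryl/alkyl diazo compound survives and C4' and C5' are not touched.

Step 19
Reactants: 30 diazo compound
Product: 31 (2S,3S)-4-{(2R,3R,4S,5R)-2,5-bis[4-(benzyloxy)phenyl]-4-[3,5-bis(benzyloxy)phenyl]oxolan-3-yl}-6-(benzyloxy)-2-[4-(benzyloxy)phenyl]-3-[3,5-bis(benzyloxy)phenyl]-2,3-dihydro-1-benzofuran (octabenzyl ether of the target)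
Conditions: Rh2(PTAD)4 (2 mol%, the enantiomer that leads to 31 being chosen by trial), CH2Cl2, −40 → 0 °C, slow addition of the cold solution of 30
Reagents that add atoms: none
Why: Proposed new method: loss of dinitrogen from 30 at the dirhodium tetracarboxylate gives an aryl/alkyl (donor/donor) rhodium carbene at C3', which takes hydride from the ether CH2 group on O1' and closes the C2'–C3' bond at once; the closest known reactions are the Rh2(PTAD)4-catalysed donor/donor carbene insertions into benzyl ether C–H bonds that give cis-2,3-diaryl-2,3-dihydrobenzofurans and the metalloporphyrin-catalysed 1,5 insertions of alkyl carbenes that give cis-2,3-disubstituted tetrahydrofurans. The tetrahydrofuran is closed by a 1,5 C–H insertion, that is C2'–C3' bond formation through a five-membered array C3'–C4'–C5'–O1'–C2' with the hydrogen migrating from C2' to C3'. C3' is controlled by the resident C4' centre: the metal with its ligands lies anti to the C4' aryl group across C3'–C4', so once the metal has left the C3' aryl group stands cis to the C4' aryl group. C2' is controlled by the carboxylate wall of the catalyst, which turns the ether aryl group away from the metal and therefore cis to the C3' aryl group, giving the 2',3',4'-all-cis, 4',5'-trans ring. The step needs chemoselectivity over 1,2-hydride shift from C4' and over attack on the electron-rich arenes; the bulky carboxylate, the low temperature and the hydridic character of the C–H bond, activated by both oxygen and aryl, are meant to secure it, and insertion into the C–H bonds of the dihydrobenzofuran would need a four-membered or bridged ring.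

Step 20
Reactants: 31 octabenzyl ether
Product: 32 (2S,3S)-4-[(2R,3R,4S,5R)-4-(3,5-dihydroxyphenyl)-2,5-bis(4-hydroxyphenyl)oxolan-3-yl]-3-(3,5-dihydroxyphenyl)-2-(4-hydroxyphenyl)-2,3-dihydro-1-benzofuran-6-ol (CNP0202577.4)
Conditions: H2 (1 atm), Pd/C (10 wt%), NaHCO3 (solid), EtOAc/MeOH, rt, stopped at full conversion
Reagents that add atoms: none
Why: Heterogeneous hydrogenolysis cleaves the eight aryl benzyl ethers faster than the more hindered ring C–O bonds at C2', C5' and C2, the bicarbonate buffer suppresses acid-promoted ionisation at these benzylic ether carbons, and no stereocentre is touched.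

**Compound list**

1 | 2-[3,5-bis(benzyloxy)phenyl]acetic acid | OC(=O)Cc1cc(OCc2ccccc2)cc(OCc2ccccc2)c1 | starting material
2 | (R)-4-benzyl-1,3-oxazolidin-2-one | O=C1N[C@H](Cc2ccccc2)CO1 | starting material
3 | [3,5-bis(benzyloxy)phenyl]acetic pivalic anhydride | CC(C)(C)C(=O)OC(=O)Cc1cc(OCc2ccccc2)cc(OCc2ccccc2)c1 | intermediate
4 | (R)-4-benzyl-3-{[3,5-bis(benzyloxy)phenyl]acetyl}-1,3-oxazolidin-2-one | O=C(Cc1cc(OCc2ccccc2)cc(OCc2ccccc2)c1)N1[C@H](Cc2ccccc2)COC1=O | intermediate
5 | 4-(benzyloxy)benzaldehyde | O=Cc1ccc(OCc2ccccc2)cc1 | starting material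
6 | O-trimethylsilyl ether of 7 | O=C(N1[C@H](Cc2ccccc2)COC1=O)[C@@H](c1cc(OCc2ccccc2)cc(OCc2ccccc2)c1)[C@H](c1ccc(OCc2ccccc2)cc1)O[Si](C)(C)C | intermediate
7 | (R)-4-benzyl-3-{(2S,3R)-3-[4-(benzyloxy)phenyl]-2-[3,5-bis(benzyloxy)phenyl]-3-hydroxypropanoyl}-1,3-oxazolidin-2-one | O=C(N1[C@H](Cc2ccccc2)COC1=O)[C@@H](c1cc(OCc2ccccc2)cc(OCc2ccccc2)c1)[C@H](c1ccc(OCc2ccccc2)cc1)O | intermediate
8 | [4-(benzyloxy)phenyl]methanol | OCc1ccc(OCc2ccccc2)cc1 | starting material
9 | 4-(benzyloxy)benzyl 2,2,2-trichloroacetimidate | N=C(OCc1ccc(OCc2ccccc2)cc1)C(Cl)(Cl)Cl | intermediate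
10 | (R)-4-benzyl-3-{(2S,3R)-3-[4-(benzyloxy)phenyl]-3-{[4-(benzyloxy)benzyl]oxy}-2-[3,5-bis(benzyloxy)phenyl]propanoyl}-1,3-oxazolidin-2-one | O=C(N1[C@H](Cc2ccccc2)COC1=O)[C@@H](c1cc(OCc2ccccc2)cc(OCc2ccccc2)c1)[C@H](c1ccc(OCc2ccccc2)cc1)OCc1ccc(OCc2ccccc2)cc1 | intermediate
11 | (2R,3R)-3-[4-(benzyloxy)phenyl]-3-{[4-(benzyloxy)benzyl]oxy}-2-[3,5-bis(benzyloxy)phenyl]propan-1-ol | OC[C@@H](c1cc(OCc2ccccc2)cc(OCc2ccccc2)c1)[C@H](c1ccc(OCc2ccccc2)cc1)OCc1ccc(OCc2ccccc2)cc1 | intermediate
12 | (2S,3R)-3-[4-(benzyloxy)phenyl]-3-{[4-(benzyloxy)benzyl]oxy}-2-[3,5-bis(benzyloxy)phenyl]propanal | O=C[C@@H](c1cc(OCc2ccccc2)cc(OCc2ccccc2)c1)[C@H](c1ccc(OCc2ccccc2)cc1)OCc1ccc(OCc2ccccc2)cc1 | intermediate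
13 | 1,3-bis(benzyloxy)-5-bromobenzene | Brc1cc(OCc2ccccc2)cc(OCc2ccccc2)c1 | starting material
14 | 2,4-bis(benzyloxy)-6-bromobenzaldehyde | O=Cc1c(Br)cc(OCc2ccccc2)cc1OCc1ccccc1 | intermediate
15 | 4-(benzyloxy)-2-bromo-6-hydroxybenzaldehyde | O=Cc1c(Br)cc(OCc2ccccc2)cc1O | intermediate
16 | 4-(benzyloxy)benzyl chloride | ClCc1ccc(OCc2ccccc2)cc1 | starting material
17 | 4-(benzyloxy)-2-{[4-(benzyloxy)benzyl]oxy}-6-bromobenzaldehyde | O=Cc1c(Br)cc(OCc2ccccc2)cc1OCc1ccc(OCc2ccccc2)cc1 | intermediate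
18 | [3,5-bis(benzyloxy)phenyl]magnesium bromide | Br[Mg]c1cc(OCc2ccccc2)cc(OCc2ccccc2)c1 | intermediate
19 | (4-(benzyloxy)-2-{[4-(benzyloxy)benzyl]oxy}-6-bromophenyl)[3,5-bis(benzyloxy)phenyl]methanol, racemic | OC(c1cc(OCc2ccccc2)cc(OCc2ccccc2)c1)c1c(Br)cc(OCc2ccccc2)cc1OCc1ccc(OCc2ccccc2)cc1 | intermediate
20 | (4-(benzyloxy)-2-{[4-(benzyloxy)benzyl]oxy}-6-bromophenyl)[3,5-bis(benzyloxy)phenyl]methanone | O=C(c1cc(OCc2ccccc2)cc(OCc2ccccc2)c1)c1c(Br)cc(OCc2ccccc2)cc1OCc1ccc(OCc2ccccc2)cc1 | intermediate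
21 | hydrazone of 20 | NN=C(c1cc(OCc2ccccc2)cc(OCc2ccccc2)c1)c1c(Br)cc(OCc2ccccc2)cc1OCc1ccc(OCc2ccccc2)cc1 | intermediate
22 | (4-(benzyloxy)-2-{[4-(benzyloxy)benzyl]oxy}-6-bromophenyl)[3,5-bis(benzyloxy)phenyl]diazomethane | [N-]=[N+]=C(c1cc(OCc2ccccc2)cc(OCc2ccccc2)c1)c1c(Br)cc(OCc2ccccc2)cc1OCc1ccc(OCc2ccccc2)cc1 | intermediate
23 | (2R,3S)-6-(benzyloxy)-2-[4-(benzyloxy)phenyl]-3-[3,5-bis(benzyloxy)phenyl]-4-bromo-2,3-dihydro-1-benzofuran (cis) | c6ccccc6COc1ccc([C@@H]2Oc3cc(OCc6ccccc6)cc(Br)c3[C@@H]2c2cc(OCc6ccccc6)cc(OCc6ccccc6)c2)cc1 | intermediate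
24 | (2S,3S)-6-(benzyloxy)-2-[4-(benzyloxy)phenyl]-3-[3,5-bis(benzyloxy)phenyl]-4-bromo-2,3-dihydro-1-benzofuran (trans) | c6ccccc6COc1ccc([C@H]2Oc3cc(OCc6ccccc6)cc(Br)c3[C@@H]2c2cc(OCc6ccccc6)cc(OCc6ccccc6)c2)cc1 | intermediate
25 | DBF-lithium (4-lithio derivative of 24) | c6ccccc6COc1ccc([C@H]2Oc3cc(OCc6ccccc6)cc([Li])c3[C@@H]2c2cc(OCc6ccccc6)cc(OCc6ccccc6)c2)cc1 | intermediate
26 | (1RS,2R,3R)-3-[4-(benzyloxy)phenyl]-3-{[4-(benzyloxy)benzyl]oxy}-2-[3,5-bis(benzyloxy)phenyl]-1-(DBF)propan-1-ol | c6ccccc6COc1ccc([C@H]2Oc3cc(OCc6ccccc6)cc(C(O)[C@@H](c5cc(OCc6ccccc6)cc(OCc6ccccc6)c5)[C@H](c5ccc(OCc6ccccc6)cc5)OCc4ccc(OCc6ccccc6)cc4)c3[C@@H]2c2cc(OCc6ccccc6)cc(OCc6ccccc6)c2)cc1 | intermediate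
27 | (2S,3R)-3-[4-(benzyloxy)phenyl]-3-{[4-(benzyloxy)benzyl]oxy}-2-[3,5-bis(benzyloxy)phenyl]-1-(DBF)propan-1-one | c6ccccc6COc1ccc([C@H]2Oc3cc(OCc6ccccc6)cc(C(=O)[C@@H](c5cc(OCc6ccccc6)cc(OCc6ccccc6)c5)[C@H](c5ccc(OCc6ccccc6)cc5)OCc4ccc(OCc6ccccc6)cc4)c3[C@@H]2c2cc(OCc6ccccc6)cc(OCc6ccccc6)c2)cc1 | intermediate
28 | N-(tert-butyldimethylsilyl)hydrazone of 27 | c6ccccc6COc1ccc([C@H]2Oc3cc(OCc6ccccc6)cc(C(=NN[Si](C)(C)C(C)(C)C)[C@@H](c5cc(OCc6ccccc6)cc(OCc6ccccc6)c5)[C@H](c5ccc(OCc6ccccc6)cc5)OCc4ccc(OCc6ccccc6)cc4)c3[C@@H]2c2cc(OCc6ccccc6)cc(OCc6ccccc6)c2)cc1 | intermediate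
29 | N-unsubstituted hydrazone of 27 | c6ccccc6COc1ccc([C@H]2Oc3cc(OCc6ccccc6)cc(C(=NN)[C@@H](c5cc(OCc6ccccc6)cc(OCc6ccccc6)c5)[C@H](c5ccc(OCc6ccccc6)cc5)OCc4ccc(OCc6ccccc6)cc4)c3[C@@H]2c2cc(OCc6ccccc6)cc(OCc6ccccc6)c2)cc1 | intermediate
30 | (2R,3R)-3-[4-(benzyloxy)phenyl]-3-{[4-(benzyloxy)benzyl]oxy}-2-[3,5-bis(benzyloxy)phenyl]-1-diazo-1-(DBF)propane | c6ccccc6COc1ccc([C@H]2Oc3cc(OCc6ccccc6)cc(C(=[N+]=[N-])[C@@H](c5cc(OCc6ccccc6)cc(OCc6ccccc6)c5)[C@H](c5ccc(OCc6ccccc6)cc5)OCc4ccc(OCc6ccccc6)cc4)c3[C@@H]2c2cc(OCc6ccccc6)cc(OCc6ccccc6)c2)cc1 | intermediate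
31 | octabenzyl ether of the target, tetrahydrofuran 2'R,3'R,4'S,5'R, dihydrobenzofuran 2S,3S | c6ccccc6COc1ccc([C@H]2Oc3cc(OCc6ccccc6)cc([C@H]4[C@@H](c5cc(OCc6ccccc6)cc(OCc6ccccc6)c5)[C@H](c5ccc(OCc6ccccc6)cc5)O[C@H]4c4ccc(OCc6ccccc6)cc4)c3[C@@H]2c2cc(OCc6ccccc6)cc(OCc6ccccc6)c2)cc1 | intermediate
32 | (2S,3S)-4-[(2R,3R,4S,5R)-4-(3,5-dihydroxyphenyl)-2,5-bis(4-hydroxyphenyl)oxolan-3-yl]-3-(3,5-dihydroxyphenyl)-2-(4-hydroxyphenyl)-2,3-dihydro-1-benzofuran-6-ol | Oc1ccc([C@H]2Oc3cc(O)cc([C@H]4[C@@H](c5cc(O)cc(O)c5)[C@H](c5ccc(O)cc5)O[C@H]4c4ccc(O)cc4)c3[C@@H]2c2cc(O)cc(O)c2)cc1 | target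

**Step count**
Total: 20 steps. Longest linear sequence: 14 steps (13 → 32 through steps 7–20).

**Steps most likely to fail**

1. Step 19 (key step). The carbene may be lost to 1,2-hydride shift from C4', or to attack on the electron-rich 3,5-bis(benzyloxy)phenyl ring at C3 of the dihydrobenzofuran, before it reaches the ether C–H bond; the ring may also close from the wrong face of the carbene. The fallback uses known chemistry with another carbene source and another class of metal carbene. It sets out from ketone 27, which is condensed with tosylhydrazide (TsNHNH2, THF/MeOH, 50 °C) to the N-tosylhydrazone F1. F1 is then heated with K2CO3 and Ru(TTP)(CO) (2 mol%; TTP = 5,10,15,20-tetra-p-tolylporphyrinate) in dioxane at 90 °C. The diazo compound 30 is released slowly by Bamford–Stevens fragmentation and is taken up at once as a ruthenium porphyrin carbene. This catalyst class is established for 1,5 insertion of alkyl carbenes with β-hydrogens into benzylic ether C–H bonds, giving cis-2,3-disubstituted tetrahydrofurans from ketone tosylhydrazones. No hydrazone oxidation and no handling of the diazo compound are needed, and the fallback comes back to the route at 31.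

2. Step 20. Hydrogenolysis may not stop at the eight O-benzyl groups: the benzylic ring C–O bonds at C2', C5' and C2 may be cleaved, or acid traces on the catalyst may open the tetrahydrofuran reversibly and epimerise C2' or C5'. The fallback replaces reduction by Lewis acid cleavage with a cation scavenger. It sets out from 31, which is treated with BCl3 and pentamethylbenzene in CH2Cl2 at −78 °C and quenched with MeOH at that temperature. The crude octaphenol is acetylated (Ac2O, pyridine) to the octaacetate F2, which can be purified on silica. Methanolysis of F2 (K2CO3 cat., MeOH, 0 °C) then comes back to the route at 32.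

3. Step 15. The hindered aryllithium may act as a base on the α-aryl aldehyde instead of adding to it, which would epimerise C4' or expel the β-alkoxide. The fallback forms the C3'–C4(aryl) bond by acyl cross-coupling under neutral conditions. It sets out from imide 10, which is cleaved with EtSLi (EtSH, n-BuLi, THF, 0 °C) to the S-ethyl thioester F3. Aryllithium 25, made from 24 as in step 15, is transmetalated with ZnCl2 to the arylzinc chloride F4. Fukuyama coupling of F3 with F4 (PdCl2(PPh3)2, 5 mol%, THF/toluene, rt) gives the ketone directly and comes back to the route at 27, with steps 5, 6 and 16 no longer needed.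

**Further compounds**
F1 | step 19 | N-tosylhydrazone of ketone 27 | c6ccccc6COc1ccc([C@H]2Oc3cc(OCc6ccccc6)cc(C(=NNS(=O)(=O)c7ccc(C)cc7)[C@@H](c5cc(OCc6ccccc6)cc(OCc6ccccc6)c5)[C@H](c5ccc(OCc6ccccc6)cc5)OCc4ccc(OCc6ccccc6)cc4)c3[C@@H]2c2cc(OCc6ccccc6)cc(OCc6ccccc6)c2)cc1
F2 | step 20 | octaacetate of 32 | CC(=O)Oc1ccc([C@H]2Oc3cc(OC(C)=O)cc([C@H]4[C@@H](c5cc(OC(C)=O)cc(OC(C)=O)c5)[C@H](c5ccc(OC(C)=O)cc5)O[C@H]4c4ccc(OC(C)=O)cc4)c3[C@@H]2c2cc(OC(C)=O)cc(OC(C)=O)c2)cc1
F3 | step 15 | S-ethyl (2S,3R)-3-[4-(benzyloxy)phenyl]-3-{[4-(benzyloxy)benzyl]oxy}-2-[3,5-bis(benzyloxy)phenyl]propanethioate | CCSC(=O)[C@@H](c1cc(OCc2ccccc2)cc(OCc2ccccc2)c1)[C@H](c1ccc(OCc2ccccc2)cc1)OCc1ccc(OCc2ccccc2)cc1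
F4 | step 15 | DBF-zinc chloride | c6ccccc6COc1ccc([C@H]2Oc3cc(OCc6ccccc6)cc([Zn]Cl)c3[C@@H]2c2cc(OCc6ccccc6)cc(OCc6ccccc6)c2)cc1
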